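1. The incoming ligand charged to this flask, 0.0150 M against 0.0050 M of starting complex, was conserved: free, bound or converted, its entries had to add up to the charge, so I kept it as a ledger.

| flask | starting complex | incoming ligand | leaving ligand | remark | time |
|---|---|---|---|---|---|
| dusk | 0.0050 M | 0.015 M | 2.5 mM | the very flask that is asked about, followed so far |  |
| flask | 0.0050 M | 0.0150 M | 2.50 mM |  | 30 min |

dusk run (percent of the starting complex charged): time / min: complex with one exchanged / % = 0.200: 7.7; 0.500: 11.7; 1.33: 13.7; 2.50: 10.1; 6.00: 5.1; 15.0: 2.0

(standard deviation of a reading: 1 percentage point)

1. the moment within 30 min at which there is most complex with one exchanged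
2. the amount of complex with one exchanged, in percent of the starting complex charged, at that time

2. The dusk run was this very flask, so I booked its readings here. The first entry was complex with one exchanged, whose highest reading, 13.7 % at 1.33 min, held 0.685 mM of incoming ligand.

3. I called 4.57 % the capture share: the part of the charged incoming ligand standing as complex with one exchanged at its peak. It was a reading, with a scatter of 1 percentage point on the percentage behind it.

4. The second entry was the remainder, 14.3 mM, more than the first entry. Yet the readings fell to 2.0 % by 15.0 min, so I booked that remainder as going where the readings did not show.

5. I committed to a peak between 0.500 min and 2.50 min, around the reading at 1.33 min. The forecast gave 1.05 min and 14.3 %, saying "the maximum falls early".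

6. The flask gave 14.4 % at 0.853 min, a capture share of 4.81 % against the 4.57 % I had read from the dusk run.

    complex with one exchanged + incoming ligand → over-reaction product (k = 0.220 L mol⁻¹ s⁻¹)
    starting complex + incoming ligand ⇌ leaving ligand + complex with one exchanged (K = 0.410, k = 0.690 L mol⁻¹ s⁻¹)
    incoming ligand → decomposed reagent (k = 0.0410 s⁻¹)
    complex with one exchanged + incoming ligand ⇌ leaving ligand + complex with two exchanged (K = 0.400, k = 0.440 L mol⁻¹ s⁻¹)
    complex with two exchanged + incoming ligand ⇌ leaving ligand + complex with three exchanged (K = 5.10, k = 1.10 L mol⁻¹ s⁻¹)

While incoming ligand stood in the flask, its half-life toward decomposed reagent, 0.28 min, was shorter than the 3.8 min of its forward step onto starting complex at 0.290 min, and at 0.853 min the ledger held 0.0125 M of decomposed reagent. By 30.0 min incoming ligand, the limiting reagent, stood at 0 % and starting complex at 99.2 %. For the neighbouring flask with 0.025 M of incoming ligand, the capture share read from the dusk run, 4.57 %, gave a peak of 22.9 % of complex with one exchanged; that flask reached 20.8 %, a capture share of 4.16 %.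

(The readings come from a simulation with constants of no real substance; scatter was added.)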